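Ring B of the target, the cyclopentane C5–C6–C8–C9–C10 (gibberellane numbering) that carries the C7 carboxyl on C6 next to the quaternary spiro centre C8, is taken back to a cyclohexanone: C5–C6–C7–C8–C9–C10 with C7 as the ketone and a diazo group on C6. Photolytic Wolff rearrangement moves C8 from C7 to C6, so one operation contracts ring B, extrudes C7 as the carboxyl carbon and keeps the C8 configuration. The diazo ketone is a 20-nor-kaurane-type ring A/B/C tricycle carrying the 19,10-lactone, the protected 2β,3β-diol, a silyl enol ether at C12 and an allyl group on C8; it comes from 7-methoxy-1-naphthoic acid.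

Key step: step 13

Remark: 7-methoxy-1-naphthoic acid is assumed to be a catalogue compound; locants follow gibberellane numbering (C1–C19), and α denotes the face of the lactone bridge, β the opposite face.

Step 1
Reactants: 1 7-methoxy-1-naphthoic acid
Product: 3 rac-7-methoxy-1-methyl-1,4-dihydronaphthalene-1-carboxylic acid, via dilithium enediolate 2 (not isolated)
Conditions: Li (3.3 equiv), NH3(l)/THF, −78 °C; then MeI, −78 °C to rt; aq. HCl work-up
Reagents that add atoms: iodomethane, CI
Why: Birch reduction of the carboxyl-bearing ring gives the 1,4-dihydro enediolate, which is C-methylated at the ipso carbon (Birch reductive alkylation), so the quaternary centre (later C4) forms as a racemate while the anisole ring, lacking a proton source, should stay aromatic.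

Step 2
Reactants: 3 rac-7-methoxy-1-methyl-1,4-dihydronaphthalene-1-carboxylic acid
Product: 5 (R)-7-methoxy-1-methyl-1,4-dihydronaphthalene-1-carboxylic acid, via phenylethylammonium salt 4 (not isolated)
Conditions: 1-phenylethylamine (0.55 equiv, the enantiomer that delivers (R)-5), EtOH/EtOAc, repeated crystallisation; then 1 M HCl/EtOAc
Reagents that add atoms: none
Why: Classical resolution by diastereomeric salt crystallisation should deliver the (R)-acid that fixes C4 of the target, the amine enantiomer being chosen by trial so that the salt of this acid is the less soluble one.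

Step 3
Reactants: 5 (R)-7-methoxy-1-methyl-1,4-dihydronaphthalene-1-carboxylic acid
Product: 6 (R)-7-hydroxy-1-methyl-1,4-dihydronaphthalene-1-carboxylic acid
Conditions: BBr3 (3 equiv), CH2Cl2, −78 to 0 °C; aqueous work-up
Reagents that add atoms: none
Why: Lewis-acid O-demethylation of the aryl methyl ether at low temperature should leave the isolated ring alkene and the quaternary centre untouched.

Step 4
Reactants: 6 (R)-7-hydroxy-1-methyl-1,4-dihydronaphthalene-1-carboxylic acid
Product: 7 dienone lactone (ring A with C2=C3 and 4-methyl, C19 lactone from C4 to O on C10 on the α face, ring B as 5,8-dien-7-one)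
Conditions: PhI(OAc)2 (1.1 equiv), (CF3)2CHOH/MeCN, 0 °C
Reagents that add atoms: none
Why: Oxidative dearomatisation of the phenol by the hypervalent iodine reagent with intramolecular capture by the carboxylic acid at the para carbon C10 (dearomatising lactonisation) closes the five-membered 19,10-lactone, and because the acid can reach C10 only on its own face the C10 configuration follows from C4.

Step 5
Reactants: 7 dienone lactone
Product: 8 2β,3β-diol of the dienone lactone
Conditions: OsO4 (3 mol %), N-methylmorpholine N-oxide (1.3 equiv), acetone/H2O, 0 °C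
Reagents that add atoms: osmium tetroxide, O=[Os](=O)(=O)=O; N-methylmorpholine N-oxide, C[N+]1([O-])CCOCC1; water, O
Why: Catalytic syn-dihydroxylation should take only the electron-rich C2=C3 bond (both dienone double bonds are electron-poor) and attack the β face, since the axial C4–C19 and C10–O bonds of the lactone bridge cover the α face, which sets C2 and C3 as the cis 2β,3β-diol.

Step 6
Reactants: 8 2β,3β-diol of the dienone lactone
Product: 9 2β,3β-O-isopropylidene dienone lactone
Conditions: 2,2-dimethoxypropane, PPTS (cat.), CH2Cl2, rt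
Reagents that add atoms: 2,2-dimethoxypropane, COC(C)(C)OC
Why: Transacetalisation of the cis-diol gives the isopropylidene acetal, which masks both hydroxyls through the later base, oxidation and photolysis steps.

Step 7
Reactants: 10 methyl vinyl ketone
Product: 11 2-(tert-butyldimethylsilyloxy)buta-1,3-diene
Conditions: TBSOTf, Et3N, Et2O, 0 °C
Reagents that add atoms: tert-butyldimethylsilyl triflate, CC(C)(C)[Si](C)(C)OS(=O)(=O)C(F)(F)F
Why: Soft enolisation and O-silylation of the methyl ketone (silyl enol ether formation) gives the 2-silyloxy diene.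

Step 8
Reactants: 9 2β,3β-O-isopropylidene dienone lactone; 11 2-(tert-butyldimethylsilyloxy)buta-1,3-diene
Product: 12 Diels–Alder adduct (ring C fused at C8–C9, 8β-H, 9β-H, silyl enol ether C12=C13, 5-en-7-one retained)
Conditions: toluene, BHT (trace), 120 °C, sealed tube
Reagents that add atoms: none
Why: Thermal Diels–Alder reaction should occur at the unhindered C8=C9 arm (C5=C6 is trisubstituted and shielded), with the CH2 terminus next to the silyloxy carbon bonding to the β-carbon C9 so that oxygen ends at C12, and with the diene approaching the α face, syn to the lactone oxygen and anti to C1 as is usual for 4-alkyl-4-acyloxycyclohexadienones, so that C9 is set with C11 α and H8, H9 cis and β.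

Step 9
Reactants: 12 Diels–Alder adduct
Product: 14 8β-allyl enone, via lithium dienolate 13 (not isolated)
Conditions: LiN(i-Pr)2 (1.1 equiv), THF, −78 °C; allyl bromide, DMPU, −78 to −20 °C
Reagents that add atoms: allyl bromide, C=CCBr
Why: The enone can be deprotonated only at C8 (α′), and alkylation of the cross-conjugated dienolate (enolate alkylation) should occur anti to the C9–C11 bond, from the β face, which sets the quaternary C8 with a β-allyl group and a cis B/C junction.

Step 10
Reactants: 14 8β-allyl enone
Product: 15 8β-allyl 7-ketone (C5 epimers)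
Conditions: [(Ph3P)CuH]6 (0.4 equiv), H2O (5 equiv), toluene, rt
Reagents that add atoms: none
Why: Copper hydride conjugate reduction of the enone should spare the allyl group, the silyl enol ether and the lactone; hydride is expected to enter C5 mainly from the lactone face, but C5 becomes trigonal again in the next step and is left undefined here.

Step 11
Reactants: 15 8β-allyl 7-ketone (C5 epimers)
Product: 16 diosphenol (6-hydroxy-5-en-7-one)
Conditions: t-BuOK (3 equiv), O2 (1 atm), t-BuOH/THF, 0 °C; then AcOH (3 equiv)
Reagents that add atoms: dioxygen, O=O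
Why: Base-mediated autoxidation at C6, the only enolisable position, gives the 6,7-dione, which should rest as its enol with C5 trigonal, so that C5 can be set afterwards under thermodynamic control.

Step 12
Reactants: 16 diosphenol
Product: 18 6-diazo-7-ketone (5β-H), via tosylhydrazone 17 (not isolated)
Conditions: TsNHNH2 (1.05 equiv), AcOH (cat.), THF, 40 °C; then Et3N (3 equiv), CH2Cl2, rt
Reagents that add atoms: p-toluenesulfonyl hydrazide, Cc1ccc(cc1)S(=O)(=O)NN
Why: Condensation at the less hindered C6 carbonyl and base-induced loss of sulfinate from the α-keto tosylhydrazone (Bamford–Stevens-type diazo formation) give the diazo ketone, and C5 should be set as 5β-H by keto/enol and hydrazone/ene-hydrazine equilibration because only this epimer keeps C6 equatorial on ring A, away from the axial 1β-H and 3β-O.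

Step 13
Reactants: 18 6-diazo-7-ketone (5β-H)
Product: 21 methyl 6β-ester with contracted ring B, via ketene 19 (not isolated), via kinetic ester mixture 20 (not isolated)
Conditions: hν (365 nm), MeOH/THF, 20 °C; evaporation; then t-BuOK (0.3 equiv), t-BuOH/THF, 40 °C
Reagents that add atoms: methanol, CO
Why: Irradiation of the cyclic, s-cis-locked α-diazo ketone expels N2 with concerted 1,2-shift of the only possible migrating group, the quaternary C8, from the carbonyl carbon C7 to the diazo carbon C6, giving ketene 19 in which C6 is bonded to C5 and C8; methanol adds to the ketene and the enol tautomerises to ester 20. The closest known reaction is the photochemical Wolff ring contraction of 2-diazocycloalkanones to cycloalkanecarboxylates. Ring B is therefore not closed by a cyclisation but contracted from six to five members by the 1,2-alkyl shift, C7 leaving the ring as the ester carbon. C8 migrates with retention and C5 is untouched; the new centre C6 is first set by protonation of the ketene-derived enol from the more open β face (mainly the 6α-ester expected) and is then equilibrated through the ester enolate by catalytic t-BuOK to the more stable 6β-ester, trans to the quaternary C4 on C5. The step needs the Wolff shift to outrun 1,2-hydride shift from C5 and carbene addition to the allyl group, which the locked s-cis geometry should secure, and long-wavelength light should leave the silyl enol ether and the alkene untouched.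

Step 14
Reactants: 21 methyl 6β-ester with contracted ring B
Product: 22 methyl ester acetonide of the target (12-oxo, 16-methylene)
Conditions: Pd(OAc)2 (10 mol %), O2 (1 atm), DMSO, 45 °C
Reagents that add atoms: none
Why: Oxidative cycloalkenylation of the silyl enol ether (the enolate of divalent palladium adds 5-exo across the allyl double bond and β-hydride elimination releases the exocyclic methylene) closes ring D between C13 and C16 on the only face the tether can reach, which sets C13 and unveils the C12 ketone.

Step 15
Reactants: 22 methyl ester acetonide of the target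
Product: 23 acetonide acid
Conditions: n-PrSLi (5 equiv), HMPA, rt; dilute HCl work-up
Reagents that add atoms: none
Why: SN2 demethylation of the hindered C7 methyl ester by thiolate (nucleophilic ester cleavage) avoids aqueous base and should leave the lactone, the ketone and the alkene untouched.

Step 16
Reactants: 23 acetonide acid
Product: 24 target, 2β,3β-dihydroxy-12-oxo-20-norgibberell-16-ene-7,19-dioic acid 19,10-lactone
Conditions: AcOH/H2O (4:1), 40 °C
Reagents that add atoms: none
Why: Mild acid hydrolysis of the isopropylidene acetal (acetal cleavage) frees the diol without base, so the retro-aldol-prone 3-hydroxy lactone and the exocyclic alkene should survive.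

Compound list
1 | 7-methoxy-1-naphthoic acid | COc1ccc2cccc(C(=O)O)c2c1 | starting material
2 | dilithium enediolate of 7-methoxy-1,4-dihydro-1-naphthoic acid | [Li+].[Li+].COc1ccc2c(c1)C(=C([O-])[O-])C=CC2 | intermediate
3 | rac-7-methoxy-1-methyl-1,4-dihydronaphthalene-1-carboxylic acid | CC1(C(=O)O)C=CCc2ccc(OC)cc21 | intermediate
4 | 1-phenylethylammonium (R)-7-methoxy-1-methyl-1,4-dihydronaphthalene-1-carboxylate (one amine enantiomer, whose configuration the SMILES omits) | C[C@@]1(C(=O)[O-])C=CCc2ccc(OC)cc21.CC([NH3+])c1ccccc1 | intermediate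
5 | (R)-7-methoxy-1-methyl-1,4-dihydronaphthalene-1-carboxylic acid | C[C@@]1(C(=O)O)C=CCc2ccc(OC)cc21 | intermediate
6 | (R)-7-hydroxy-1-methyl-1,4-dihydronaphthalene-1-carboxylic acid | C[C@@]1(C(=O)O)C=CCc2ccc(O)cc21 | intermediate
7 | dienone lactone: 4-methyl-7-oxo-2,5,8-triene of rings A/B with the 19,10-lactone on the α face | O=C1C=C[C@@]23CC=C[C@@](C)(C(=O)O2)C3=C1 | intermediate
8 | 2β,3β-dihydroxy-5,8-dien-7-one 19,10-lactone | O=C1C=C[C@@]23C[C@H](O)[C@H](O)[C@@](C)(C(=O)O2)C3=C1 | intermediate
9 | 2β,3β-O-isopropylidene-5,8-dien-7-one 19,10-lactone | O=C1C=C[C@@]23C[C@H](O5)[C@H](OC5(C)C)[C@@](C)(C(=O)O2)C3=C1 | intermediate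
10 | methyl vinyl ketone | CC(=O)C=C | starting material
11 | 2-(tert-butyldimethylsilyloxy)buta-1,3-diene | C=CC(=C)O[Si](C)(C)C(C)(C)C | intermediate
12 | Diels–Alder adduct: rings A/B/C, 8β-H, 9β-H, 12-silyloxy-12(13)-ene, 5-en-7-one, acetonide, lactone | O=C1C=C2[C@](C)(C(=O)O3)[C@@H](OC4(C)C)[C@@H](O4)C[C@@]23[C@@H]5CC(O[Si](C)(C)C(C)(C)C)=CC[C@@H]51 | intermediate
13 | lithium 5,7(8)-dienolate of the adduct | [Li+].[O-]C1=C5CC=C(O[Si](C)(C)C(C)(C)C)C[C@H]5[C@@]23C[C@H](O4)[C@H](OC4(C)C)[C@@](C)(C(=O)O2)C3=C1 | intermediate
14 | 8β-allyl-5-en-7-one (silyl enol ether, acetonide, lactone) | O=C1C=C2[C@](C)(C(=O)O3)[C@@H](OC4(C)C)[C@@H](O4)C[C@@]23[C@@H]5CC(O[Si](C)(C)C(C)(C)C)=CC[C@@]51CC=C | intermediate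
15 | 8β-allyl 7-ketone, mixture of C5 epimers | O=C1CC2[C@](C)(C(=O)O3)[C@@H](OC4(C)C)[C@@H](O4)C[C@@]23[C@@H]5CC(O[Si](C)(C)C(C)(C)C)=CC[C@@]51CC=C | intermediate
16 | diosphenol: 8β-allyl-6-hydroxy-5-en-7-one | O=C1C(O)=C2[C@](C)(C(=O)O3)[C@@H](OC4(C)C)[C@@H](O4)C[C@@]23[C@@H]5CC(O[Si](C)(C)C(C)(C)C)=CC[C@@]51CC=C | intermediate
17 | 6-tosylhydrazono-7-ketone, 5β-H | O=C1C(=NNS(=O)(=O)c6ccc(C)cc6)[C@@H]2[C@](C)(C(=O)O3)[C@@H](OC4(C)C)[C@@H](O4)C[C@@]23[C@@H]5CC(O[Si](C)(C)C(C)(C)C)=CC[C@@]51CC=C | intermediate
18 | 6-diazo-7-ketone, 5β-H | O=C1C(=[N+]=[N-])[C@@H]2[C@](C)(C(=O)O3)[C@@H](OC4(C)C)[C@@H](O4)C[C@@]23[C@@H]5CC(O[Si](C)(C)C(C)(C)C)=CC[C@@]51CC=C | intermediate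
19 | ring-B-contracted ketene (C6=C7=O) | O=C=C1[C@@H]2[C@](C)(C(=O)O3)[C@@H](OC4(C)C)[C@@H](O4)C[C@@]23[C@@H]5CC(O[Si](C)(C)C(C)(C)C)=CC[C@@]51CC=C | intermediate
20 | methyl 7-ester, mixture of C6 epimers | COC(=O)C1[C@@H]2[C@](C)(C(=O)O3)[C@@H](OC4(C)C)[C@@H](O4)C[C@@]23[C@@H]5CC(O[Si](C)(C)C(C)(C)C)=CC[C@@]51CC=C | intermediate
21 | methyl 6β-ester (5β-H, 8β-allyl, silyl enol ether, acetonide, lactone) | COC(=O)[C@H]1[C@@H]2[C@](C)(C(=O)O3)[C@@H](OC4(C)C)[C@@H](O4)C[C@@]23[C@@H]5CC(O[Si](C)(C)C(C)(C)C)=CC[C@@]51CC=C | intermediate
22 | methyl ester acetonide of the target | C=C1C[C@]23C[C@H]1C(=O)C[C@H]2[C@@]12C[C@H](O4)[C@H](OC4(C)C)[C@@](C)(C(=O)O1)[C@H]2[C@@H]3C(=O)OC | intermediate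
23 | acetonide acid | C=C1C[C@]23C[C@H]1C(=O)C[C@H]2[C@@]12C[C@H](O4)[C@H](OC4(C)C)[C@@](C)(C(=O)O1)[C@H]2[C@@H]3C(=O)O | intermediate
24 | CNP0307952.1, 2β,3β-dihydroxy-12-oxo-20-norgibberell-16-ene-7,19-dioic acid 19,10-lactone | C=C1C[C@]23C[C@H]1C(=O)C[C@H]2[C@@]12C[C@H](O)[C@H](O)[C@@](C)(C(=O)O1)[C@H]2[C@@H]3C(=O)O | target

Total step count: 16. Longest linear sequence: 15 (steps 1–6 and 8–16; step 7 is a one-step branch).

Steps most likely to fail:

Step 4. The carboxylate may attack the ortho carbon C6 of the oxidised phenol instead of C10, which would rearomatise to a benzofuranone, or the solvent may intercept the cation. The fallback sets out from 5: a second Birch reduction (Li, NH3, t-BuOH, THF, −78 °C) would reduce the anisole ring to the enol ether diene acid F1. Aqueous oxalic acid and then CF3CO2H would hydrolyse the enol ether and add the C19 acid across the tetrasubstituted C5=C10 bond (protolactonisation) to give the saturated keto lactone F2. Twofold dehydrogenation of the cyclohexanone with IBX (DMSO, 75 °C) would come back to the route at 7.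

Step 9. Facial selectivity at the trigonal C8 may be poor, or O-allylation may compete. The fallback sets out from 9: α-iodination with I2/pyridine at C8 of the unhindered dienone arm would give the 8-iodo dienone F3, and Stille coupling (allylSnBu3, Pd2(dba)3, AsPh3) the 8-allyl dienone F4. A Lewis-acid-promoted Diels–Alder reaction with 11 (AlBr3/AlMe3, toluene/CH2Cl2, −5 °C) would then form C8–C14 and C9–C11 suprafacially, so that the allyl group and H9 are cis by necessity; this comes back to the route at 14.

Step 13. The photogenerated carbene may undergo 1,2-hydride shift from C5 or add to the allyl group, and epimerisation at C6 may stay incomplete. The fallback sets out from 18: protonolysis with HBr (Et2O, −30 °C) would give the 6-bromo 7-ketone F5. NaOMe in MeOH would then induce the semibenzilic (quasi-Favorskii) rearrangement, in which methoxide adds to C7 and C8 shifts to C6 with loss of bromide, and the same methoxide would equilibrate C6; this comes back to the route at 21.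

Further compounds
F1 | step 4 | (R)-7-methoxy-1-methyl-1,4,5,8-tetrahydronaphthalene-1-carboxylic acid (enol ether diene acid) | C[C@@]1(C(=O)O)C=CCC2=C1CC(OC)=CC2
F2 | step 4 | saturated 7-keto 19,10-lactone with C2=C3, 5β-H | O=C1CC[C@@]23CC=C[C@@](C)(C(=O)O2)[C@H]3C1
F3 | step 9 | 8-iodo-2β,3β-O-isopropylidene-5,8-dien-7-one 19,10-lactone | O=C1C(I)=C[C@@]23C[C@H](O5)[C@H](OC5(C)C)[C@@](C)(C(=O)O2)C3=C1
F4 | step 9 | 8-allyl-2β,3β-O-isopropylidene-5,8-dien-7-one 19,10-lactone | O=C1C(CC=C)=C[C@@]23C[C@H](O5)[C@H](OC5(C)C)[C@@](C)(C(=O)O2)C3=C1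
F5 | step 13 | 6-bromo-7-ketone (5β-H, C6 epimers) | O=C1C(Br)[C@@H]2[C@](C)(C(=O)O3)[C@@H](OC4(C)C)[C@@H](O4)C[C@@]23[C@@H]5CC(O[Si](C)(C)C(C)(C)C)=CC[C@@]51CC=C
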